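**Retrosynthetic overview**
1. The C16 methyl and the C11 carbinol are set last: exo-face hydrogenation of a 15-oxo-16-ene and electron-transfer reduction of an 11-ketone.
2. Ring D: light-driven 5-exo vinyl-radical closure (C16 to C13) onto a ring C enone; C15–C17 arrive by aldol of the C8 lactone enolate with 2-bromoacrolein.
3. Rings B and C in one operation: intramolecular Michael addition (C9–C8) and aldol condensation (C12–C13) of a 4-oxobut-2-enoate ester of the C20 alcohol.
4. C10 quaternary centre: photocatalytic addition of the hydroxymethyl radical of methanol (C20) to a ring A butenolide made by carbonylative lactonisation.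
5. The C4 quaternary centre comes from (S)-carvone (reductive aldol, then excision of the isopropenyl group). Ring order: A, A-lactone, B + C, D.

Assumption: C-numbers (C1–C20) are the ent-kaurane positions of the target; (2E)-4,4-dimethoxybut-2-enoic acid and 2-bromoacrolein are taken as purchasable.

**Step 1**
Reactants: 1 (S)-(+)-carvone
Product: 3 (2S,5S)-2-(hydroxymethyl)-2-methyl-5-(prop-1-en-2-yl)cyclohexan-1-one, via lithium enolate 2 (not isolated)
Conditions: LiBH(s-Bu)3, THF, −78 °C; then CH2O (gas), −78 °C; H2O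
Reagents that add atoms: formaldehyde, C=O
Why: Conjugate hydride reduction gives the C2 enolate regiospecifically and the aldol with formaldehyde occurs by axial attack on the half-chair with the isopropenyl group equatorial, so CH2OH enters cis to it and the quaternary centre (later C4) is set as 2S (reductive aldol reaction).

**Step 2**
Reactants: 3 (2S,5S)-2-(hydroxymethyl)-2-methyl-5-(prop-1-en-2-yl)cyclohexan-1-one
Product: 5 (2S)-2-(hydroxymethyl)-2-methylcyclohexan-1-one, via methoxy hydroperoxide 4 (not isolated)
Conditions: O3, MeOH, −78 °C; then FeSO4·7H2O, PhSH, 0 °C to rt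
Reagents that add atoms: none
Why: Criegee ozonolysis in methanol, iron-induced O–O cleavage, β-scission and hydrogen-atom transfer from the thiol replace the isopropenyl group by H (dealkenylative hydrogenation), leaving the quaternary centre as the only stereocentre.

**Step 3**
Reactants: 5 (2S)-2-(hydroxymethyl)-2-methylcyclohexan-1-one; 6 methallyl bromide
Product: 8 (2S)-2-(hydroxymethyl)-2-methyl-6-(2-methylprop-2-en-1-yl)cyclohexan-1-one, via dilithium alkoxide enolate 7 (not isolated)
Conditions: LiN(i-Pr)2 (2.2 equiv), THF, −78 °C; then 6; H2O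
Reagents that add atoms: none
Why: The only enolisable position (later C10) is C-alkylated by SN2 reaction (ketone enolate alkylation); the new centre is a mixture and becomes sp2 in step 4.

**Step 4**
Reactants: 8 (2S)-2-(hydroxymethyl)-2-methyl-6-(2-methylprop-2-en-1-yl)cyclohexan-1-one
Product: 11 (6S)-6-(hydroxymethyl)-6-methyl-2-(2-methylprop-2-en-1-yl)cyclohex-1-en-1-yl trifluoromethanesulfonate, via trimethylsilyl ether 9 (not isolated), via silyl ether enol triflate 10 (not isolated)
Conditions: Me3SiCl, NEt3, CH2Cl2, 0 °C; then KN(SiMe3)2, PhNTf2, THF, −78 to 0 °C; then K2CO3 (cat.), MeOH, 0 °C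
Reagents that add atoms: N-phenylbis(trifluoromethanesulfonimide), O=S(=O)(N(c1ccccc1)S(=O)(=O)C(F)(F)F)C(F)(F)F
Why: After in-situ O-silylation the ketone can enolise only toward C10 (C4 is quaternary) and the potassium enolate is trapped on oxygen (enol triflate formation), the silyl group then being removed by methanolysis; no stereocentre is touched.

**Step 5**
Reactants: 11 (6S)-6-(hydroxymethyl)-6-methyl-2-(2-methylprop-2-en-1-yl)cyclohex-1-en-1-yl trifluoromethanesulfonate
Product: 12 (3aR)-3a-methyl-7-(2-methylprop-2-en-1-yl)-3a,4,5,6-tetrahydro-2-benzofuran-1(3H)-one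
Conditions: Pd(PPh3)4 (5 mol %), CO (1 atm), NEt3, MeCN, 65 °C
Reagents that add atoms: carbon monoxide, [C-]#[O+]
Why: Oxidative addition of zerovalent palladium, CO insertion and capture of the acyl-palladium by the neighbouring primary alcohol close the butenolide (carbonylative lactonisation), which outpaces insertion of the remote alkene.

**Step 6**
Reactants: 12 (3aR)-3a-methyl-7-(2-methylprop-2-en-1-yl)-3a,4,5,6-tetrahydro-2-benzofuran-1(3H)-one
Product: 13 (3aR,7R,7aR)-7-(hydroxymethyl)-3a-methyl-7-(2-methylprop-2-en-1-yl)hexahydro-2-benzofuran-1(3H)-one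
Conditions: Ir[dF(CF3)ppy]2(dtbbpy)PF6 (1 mol %), quinuclidine (10 mol %), Bu4N(H2PO4) (25 mol %), MeOH/MeCN, 450 nm LEDs, rt, degassed
Reagents that add atoms: methanol, CO
Why: Proposed new method: the photo-oxidised quinuclidine abstracts the hydridic C–H of phosphate-bound methanol, the nucleophilic hydroxymethyl radical adds to the β-carbon C10 of the planar ring-fused butenolide on the face away from the pseudo-axial C4 methyl, and the α-lactonyl radical is reduced by the reduced iridium photocatalyst and protonated at C5 opposite the new CH2OH to give the cis-fused lactone, setting C10 (quaternary) and C5; the closest known reaction type is the photoredox/hydrogen-atom-transfer α-C–H alkylation of alcohols with acrylates (Giese addition of α-hydroxyalkyl radicals), not yet shown for methanol adding to a fully substituted butenolide β-carbon.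

**Step 7**
Reactants: 13 (3aR,7R,7aR)-7-(hydroxymethyl)-3a-methyl-7-(2-methylprop-2-en-1-yl)hexahydro-2-benzofuran-1(3H)-one
Product: 14 (3aR,7R,7aR)-7-(hydroxymethyl)-3a-methyl-7-(2-oxopropyl)hexahydro-2-benzofuran-1(3H)-one
Conditions: O3, CH2Cl2/MeOH, −78 °C; then Me2S
Reagents that add atoms: ozone, [O-][O+]=O
Why: Ozonolysis of the only alkene with reductive work-up turns the methallyl group into the acetonyl group (C9, C11, C12) under neutral conditions that do not move the lactone onto the free C20 alcohol.

**Step 8**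
Reactants: 14 (3aR,7R,7aR)-7-(hydroxymethyl)-3a-methyl-7-(2-oxopropyl)hexahydro-2-benzofuran-1(3H)-one; 15 (2E)-4,4-dimethoxybut-2-enoic acid
Product: 16 (2E)-4,4-dimethoxybut-2-enoate ester of alcohol 14
Conditions: DCC, DMAP (cat.), CH2Cl2, 0 °C to rt
Reagents that add atoms: none
Why: Steglich esterification acylates the primary C20 alcohol (bringing in C7, C8, C14, C13) and so also blocks its migration onto the C6 carbonyl; no stereocentre is affected.

**Step 9**
Reactants: 16 (2E)-4,4-dimethoxybut-2-enoate ester of alcohol 14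
Product: 19 tricyclic enone (rings A, B, C; C11 ketone, C12=C13), via enal ester 17 (not isolated), via keto aldehyde 18 (not isolated)
Conditions: TFA, H2O, CH2Cl2, 0 °C; then pyrrolidine (20 mol %), AcOH (20 mol %), toluene, 60 °C
Reagents that add atoms: none
Why: Acid unmasks the aldehyde, the ketone enol/enamine at C9 adds 6-exo to C8 (β to the aldehyde) and the methyl group C12 then condenses with the aldehyde C13 (Robinson-type Michael addition/aldol condensation), closing rings B and C; the epimerisable C9 settles with ring C on the side of the C1 methylene of the spiro centre C10, away from the bulkier C5, which is the target configuration.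

**Step 10**
Reactants: 19 tricyclic enone
Product: 20 ethylene ketal of 19
Conditions: (Me3SiOCH2)2, Me3SiOTf (cat.), CH2Cl2, −78 to −20 °C
Reagents that add atoms: 1,2-bis(trimethylsilyloxy)ethane, C[Si](C)(C)OCCO[Si](C)(C)C
Why: Noyori ketalisation masks the enone so that the lactone α-hydrogen at C8 is the only readily removed proton in the next step; the double bond stays at C12=C13.

**Step 11**
Reactants: 20 ethylene ketal of 19; 21 2-bromoacrolein
Product: 24 enone aldol (C8 bearing CH(OH)C(Br)=CH2), via lithium lactone enolate 22 (not isolated), via ketal aldol 23 (not isolated)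
Conditions: LiN(i-Pr)2, THF, −78 °C; then 21, −78 °C; then 1 M HCl, THF, rt
Reagents that add atoms: water, O
Why: The ring-fusion lactone enolate at C8 (C5–H of the other lactone lies between two quaternary carbons and is left alone) adds to the aldehyde on the face cis to H9, away from ring C and the axial C1, giving the cis-fused B/C system and the quaternary C8 (aldol addition); C15 is a mixture removed in step 14 and the acid work-up frees the enone.

**Step 12**
Reactants: 24 enone aldol
Product: 25 tetracyclic 11-ketone with 15-OH and 16-methylene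
Conditions: (Me3Si)3SiH (1.5 equiv), Ir[dF(CF3)ppy]2(dtbbpy)PF6 (1 mol %), DME, 450 nm LEDs, rt
Reagents that add atoms: none
Why: The silyl radical abstracts bromine and the vinyl σ-radical at C16, held over ring C by C8, adds 5-exo to the enone β-carbon C13 (photo-initiated Giese-type radical cyclisation), closing ring D and setting C13 by necessity; the α-keto radical takes H from the silane.

**Step 13**
Reactants: 25 tetracyclic 11-ketone
Product: 26 11,15-diol with 16-methylene (11-OH equatorial, anti to the C15–C16 bridge)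
Conditions: SmI2 (2.5 equiv), THF/MeOH (10:1), −78 °C
Reagents that add atoms: none
Why: Electron-transfer reduction of the only ketone goes through the ketyl/organosamarium, which is protonated to the more stable equatorial alcohol with OH anti to the two-carbon bridge, as in dissolving-metal reductions of 11-oxo steroids (SmI2 ketone reduction); lactones and the allylic alcohol are inert at −78 °C.

**Step 14**
Reactants: 26 11,15-diol with 16-methylene
Product: 27 15-oxo-16-ene with 11-OH
Conditions: MnO2 (20 equiv), CH2Cl2, rt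
Reagents that add atoms: none
Why: MnO2 oxidises only the allylic C15 alcohol to the enone (allylic alcohol oxidation) and leaves the saturated C11 alcohol.

**Step 15**
Reactants: 27 15-oxo-16-ene with 11-OH
Product: 28 guidongnin C
Conditions: H2 (1 atm), Pd/C (10 %), EtOAc, rt
Reagents that add atoms: none
Why: Heterogeneous hydrogenation delivers H2 to the exocyclic enone from the exo face on the side of C14, so the C16 methyl ends syn to C12 as in the target (catalytic hydrogenation).

**Compound list**
1 | (S)-(+)-carvone, (5S)-2-methyl-5-(prop-1-en-2-yl)cyclohex-2-en-1-one | CC(=C)[C@H]1CC=C(C)C(=O)C1 | starting material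
2 | lithium (5S)-2-methyl-5-(prop-1-en-2-yl)cyclohex-1-en-1-olate | CC(=C)[C@H]1CCC(C)=C(O[Li])C1 | intermediate
3 | (2S,5S)-2-(hydroxymethyl)-2-methyl-5-(prop-1-en-2-yl)cyclohexan-1-one (CH2OH cis to isopropenyl) | O=C1C[C@@H](C(C)=C)CC[C@@]1(C)CO | intermediate
4 | (2S,5S)-5-(1-hydroperoxy-1-methoxyethyl)-2-(hydroxymethyl)-2-methylcyclohexan-1-one (side-chain centre unassigned) | O=C1C[C@@H](C(C)(OC)OO)CC[C@@]1(C)CO | intermediate
5 | (2S)-2-(hydroxymethyl)-2-methylcyclohexan-1-one | O=C1CCCC[C@@]1(C)CO | intermediate
6 | methallyl bromide, 3-bromo-2-methylprop-1-ene | C=C(C)CBr | starting material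
7 | dilithium alkoxide enolate of 5 | [Li]OC[C@]1(C)CCCC=C1O[Li] | intermediate
8 | (2S)-2-(hydroxymethyl)-2-methyl-6-(2-methylprop-2-en-1-yl)cyclohexan-1-one (C6 epimers) | O=C1C(CC(C)=C)CCC[C@@]1(C)CO | intermediate
9 | trimethylsilyl ether of 8 | O=C1C(CC(C)=C)CCC[C@@]1(C)CO[Si](C)(C)C | intermediate
10 | (6S)-6-methyl-2-(2-methylprop-2-en-1-yl)-6-[(trimethylsilyloxy)methyl]cyclohex-1-en-1-yl trifluoromethanesulfonate | C=C(C)CC1=C(OS(=O)(=O)C(F)(F)F)[C@](C)(CO[Si](C)(C)C)CCC1 | intermediate
11 | (6S)-6-(hydroxymethyl)-6-methyl-2-(2-methylprop-2-en-1-yl)cyclohex-1-en-1-yl trifluoromethanesulfonate | C=C(C)CC1=C(OS(=O)(=O)C(F)(F)F)[C@](C)(CO)CCC1 | intermediate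
12 | (3aR)-3a-methyl-7-(2-methylprop-2-en-1-yl)-3a,4,5,6-tetrahydro-2-benzofuran-1(3H)-one (C5=C10 butenolide) | C=C(C)CC1=C2C(=O)OC[C@]2(C)CCC1 | intermediate
13 | (3aR,7R,7aR)-7-(hydroxymethyl)-3a-methyl-7-(2-methylprop-2-en-1-yl)hexahydro-2-benzofuran-1(3H)-one (cis lactone; CH2OH anti to the angular methyl) | C=C(C)C[C@@]1(CCC[C@@]2(C)COC(=O)[C@H]21)CO | intermediate
14 | (3aR,7R,7aR)-7-(hydroxymethyl)-3a-methyl-7-(2-oxopropyl)hexahydro-2-benzofuran-1(3H)-one | CC(=O)C[C@@]1(CCC[C@@]2(C)COC(=O)[C@H]21)CO | intermediate
15 | (2E)-4,4-dimethoxybut-2-enoic acid | COC(OC)/C=C/C(=O)O | starting material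
16 | (2E)-4,4-dimethoxybut-2-enoate ester of alcohol 14 (ester on C20–O) | CC(=O)C[C@@]1(CCC[C@@]2(C)COC(=O)[C@H]21)COC(=O)/C=C/C(OC)OC | intermediate
17 | (2E)-4-oxobut-2-enoate ester of alcohol 14 | CC(=O)C[C@@]1(CCC[C@@]2(C)COC(=O)[C@H]21)COC(=O)/C=C/C=O | intermediate
18 | keto aldehyde: ring B δ-lactone closed by C9–C8; C9 bears acetyl (C11, C12), C8 bears CH2CHO (C14, C13); C8 epimers | CC(=O)[C@@H]1C(CC=O)C(=O)OC[C@]12CCC[C@@]3(C)COC(=O)[C@H]32 | intermediate
19 | tricyclic enone: rings A, B, C with both lactones, C11 ketone, C12=C13, H9 as in the target, C8–H unassigned | O=C1C=CCC2C(=O)OC[C@]3(CCC[C@@]4(C)COC(=O)[C@H]43)[C@H]12 | intermediate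
20 | 11,11-ethylenedioxy ketal of 19 | O1CCOC12C=CCC3C(=O)OC[C@]4(CCC[C@@]5(C)COC(=O)[C@H]54)[C@H]23 | intermediate
21 | 2-bromoacrolein, 2-bromoprop-2-enal | C=C(Br)C=O | starting material
22 | lithium enolate (C7=C8, C7–OLi) of 20 | O1CCOC12C=CCC3=C(O[Li])OC[C@]4(CCC[C@@]5(C)COC(=O)[C@H]54)[C@H]23 | intermediate
23 | ketal aldol: 20 with CH(OH)C(Br)=CH2 (C15–C17) on C8, cis to H9; C15 epimers | C=C(Br)C(O)[C@]12CC=CC3(OCCO3)[C@H]1[C@@]1(CCC[C@@]3(C)COC(=O)[C@H]31)COC2=O | intermediate
24 | enone aldol: 19 with CH(OH)C(Br)=CH2 on C8, cis to H9; C15 epimers | C=C(Br)C(O)[C@]12CC=CC(=O)[C@H]1[C@@]1(CCC[C@@]3(C)COC(=O)[C@H]31)COC2=O | intermediate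
25 | 15-hydroxy-11-oxo-6,7-seco-ent-kaur-16-ene-6,19:7,20-diolide (C15 epimers) | C=C1C(O)[C@]23C[C@H]1CC(=O)[C@H]2[C@@]1(CCC[C@@]2(C)COC(=O)[C@H]21)COC3=O | intermediate
26 | 11,15-dihydroxy-6,7-seco-ent-kaur-16-ene-6,19:7,20-diolide, 11-OH anti to the C15–C16 bridge (C15 epimers) | C=C1C(O)[C@]23C[C@H]1C[C@@H](O)[C@H]2[C@@]1(CCC[C@@]2(C)COC(=O)[C@H]21)COC3=O | intermediate
27 | 11-hydroxy-15-oxo-6,7-seco-ent-kaur-16-ene-6,19:7,20-diolide, 11-OH anti to the C15–C16 bridge | C=C1C(=O)[C@]23C[C@H]1C[C@@H](O)[C@H]2[C@@]1(CCC[C@@]2(C)COC(=O)[C@H]21)COC3=O | intermediate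
28 | guidongnin C: 11-hydroxy-15-oxo-6,7-seco-ent-kaurane-6,19:7,20-diolide, 16-CH3 syn to C12, (4R,5R,8S,9S,10R,11R,13S,16R) | C[C@H]1C(=O)[C@]23C[C@H]1C[C@@H](O)[C@H]2[C@@]1(CCC[C@@]2(C)COC(=O)[C@H]21)COC3=O | target

**Step count and risk**
Total step count: 15. Longest linear sequence: 15 steps (1 to 28).

The three steps most likely to fail:

Step 6, the proposed new hydroxymethylation. The hindered, fully substituted β-carbon may react slowly, and the free C20 alcohol could migrate onto the C6 carbonyl. The fallback uses known chemistry, sets out from 12 and returns at 14. Copper-mediated conjugate addition of a vinyl group (CH2=CHMgBr, CuBr·SMe2, Me3SiCl, THF, −78 °C, then dilute HCl) occurs anti to the angular methyl and gives the vinyl lactone F1. Ozonolysis (O3, CH2Cl2/MeOH, then Me2S) cleaves both alkenes to the keto aldehyde F2. NaBH(OAc)3 in CH2Cl2 reduces only the aldehyde and delivers 14, so step 7 is no longer needed.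

Step 9, the one-pot Michael addition/aldol condensation. The hindered C9 may fail to add, or the enal may polymerise under amine catalysis. The fallback sets out from 16 and returns at 19. t-BuMe2SiOTf and NEt3 give the more substituted silyl enol ether F3 (C9=C11). Catalytic Me3SiOTf at −78 °C ionises the acetal, and the enol ether closes ring B by a Mukaiyama–Michael addition at C8 to give the methyl enol ether lactone F4. Aqueous TFA unmasks the aldehyde 18, and TsOH in toluene at 80 °C completes the aldol condensation to 19.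

Step 13, the facial outcome of the C11 reduction. A kinetic pathway would give the axial epimer with OH toward the bridge. The fallback sets out from 24 and returns at 26. The enone is reduced before ring D exists: NaBH4 with CeCl3·7H2O in MeOH at −78 °C (Luche reduction, hydride anti to the C9–C10 bond) gives the allylic alcohol F5. The photochemical radical cyclisation of step 12 applied to F5 then gives 26 directly, bypassing 25.

**Further compounds**
F1 | step 6 | vinyl lactone: 13 with CH=CH2 in place of CH2OH on C10 | C=C(C)C[C@@]1(CCC[C@@]2(C)COC(=O)[C@H]21)C=C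
F2 | step 6 | keto aldehyde: 14 with CHO in place of CH2OH on C10 | CC(=O)C[C@@]1(CCC[C@@]2(C)COC(=O)[C@H]21)C=O
F3 | step 9 | (Z)-tert-butyldimethylsilyl enol ether (C9=C11) of 16 | C/C(O[Si](C)(C)C(C)(C)C)=C/[C@@]1(CCC[C@@]2(C)COC(=O)[C@H]21)COC(=O)/C=C/C(OC)OC
F4 | step 9 | methyl enol ether lactone: 18 with CH=CH–OMe on C8 in place of CH2CHO (C8 epimers) | CC(=O)[C@@H]1C(C=COC)C(=O)OC[C@]12CCC[C@@]3(C)COC(=O)[C@H]32
F5 | step 13 | allylic alcohol: 24 with the C11 ketone reduced to CH–OH, OH cis to C10 (C15 epimers) | C=C(Br)C(O)[C@]12CC=C[C@@H](O)[C@H]1[C@@]1(CCC[C@@]3(C)COC(=O)[C@H]31)COC2=O
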